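**Retrosynthetic overview**

1. Target 10 ⇒ methyl ketone 7 + 4-hydroxybenzaldehyde 8: the enone C=C is made last by Claisen–Schmidt condensation, which also sets the E geometry.
2. 7 ⇒ aryl iodide 2 + epoxide 5: the aryl–CH2 bond (key bond) comes from a blue-light nickel cross-electrophile coupling, run before the enone exists because a chalcone would trap radicals and absorb light.
3. 2 ⇐ 1 by iodination at C3'; 5 ⇐ methyl (S)-glycidate 3 + 2 MeMgCl. The only stereocentre is bought in 3 and is never a reaction centre.
4. Rings: none is built. Rings A and B are bought in 1 and 8; the oxirane of 3 is carried into 5 and opened in the key step.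

Assumption: the single stereocentre of the target is (S) as read from the SMILES, and compounds 1, 3 and 8 are taken as catalogue chemicals.

**Route**

Step 1
Reactants: 1 2',4'-dihydroxy-6'-methoxyacetophenone
Product: 2 3'-iodo-2',4'-dihydroxy-6'-methoxyacetophenone [1-(2,4-dihydroxy-3-iodo-6-methoxyphenyl)ethan-1-one]
Conditions: I2 (0.4 equiv), HIO3 (0.2 equiv), EtOH/H2O (4:1), 35 °C, 2 h
Reagents that add atoms: iodine, II; iodic acid, OI(=O)=O
Why: Electrophilic aromatic iodination (SEAr) should go to C3', the ring carbon flanked by the two free hydroxyls, by analogy with the iodination of 2,4-dihydroxyacetophenone under these conditions; HIO3 re-oxidises the iodide so that all iodine ends up in the product.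

Step 2
Reactants: 3 methyl (S)-oxirane-2-carboxylate [methyl (S)-glycidate]
Product: 5 (S)-2-(oxiran-2-yl)propan-2-ol, via (S)-1-(oxiran-2-yl)ethan-1-one 4 (not isolated)
Conditions: MeMgCl (2.2 equiv), THF, −78 → −40 °C; sat. aq NH4Cl at −40 °C; bulb-to-bulb distillation
Reagents that add atoms: methylmagnesium chloride, C[Mg]Cl
Why: Double Grignard addition to the ester (through ketone 4) should outrun attack on the oxirane at low temperature, and the bought stereocentre is neither deprotonated nor substituted, so 5 keeps the (S) configuration.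

Step 3
Reactants: 2 3'-iodo-2',4'-dihydroxy-6'-methoxyacetophenone; 5 (S)-2-(oxiran-2-yl)propan-2-ol (1.5 equiv)
Product: 7 1-[3-[(2S)-2,3-dihydroxy-3-methylbutyl]-2,4-dihydroxy-6-methoxyphenyl]ethan-1-one, via (2R)-1-iodo-3-methylbutane-2,3-diol 6 (not isolated)
Conditions: NiBr2(dme) (10 mol %; dme = 1,2-dimethoxyethane), 4,4'-di-tert-butyl-2,2'-bipyridine (12 mol %), 4CzIPN [2,4,5,6-tetrakis(carbazol-9-yl)isophthalonitrile] (2 mol %), Hantzsch ester (1.5 equiv), 2,6-lutidine (1.2 equiv), NaI (20 mol %), degassed DMA, 450 nm LEDs, 25 °C, 16 h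
Reagents that add atoms: none
Why: Proposed new method: a titanium-free nickel/photoredox cross-electrophile coupling run on a free, doubly ortho-hydroxylated aryl iodide, in which lutidinium iodide opens 5 by SN2 at its CH2 terminus to iodohydrin 6, zerovalent nickel inserts into the C–I bond of 2, monovalent nickel abstracts iodine from 6 to give the primary radical, the arylnickel species traps it, and C(sp2)–C(sp3) reductive elimination from trivalent nickel forms the aryl–CH2 bond while photoexcited 4CzIPN and Hantzsch ester return nickel to the zerovalent state; each turnover releases lutidinium iodide, which feeds the next molecule of 5 into 6; the medium stays weakly acidic and reducing, so the phenols stay protonated and unoxidised and the ketone is left alone; the C–O bond at the stereocentre is never broken, so the product is (S) (the descriptor of 6 is R only because CH2I outranks the carbinol carbon); the closest known reaction type is the nickel/photoredox (and the thermal nickel/iodide) reductive coupling of aryl iodides with terminal aliphatic epoxides through iodohydrins, not yet shown on unprotected 2,6-dihydroxyaryl iodides or with a Hantzsch ester/pyridinium iodide relay.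

Step 4
Reactants: 7 1-[3-[(2S)-2,3-dihydroxy-3-methylbutyl]-2,4-dihydroxy-6-methoxyphenyl]ethan-1-one; 8 4-hydroxybenzaldehyde (1.5 equiv)
Product: 10 (E)-1-[3-[(2S)-2,3-dihydroxy-3-methylbutyl]-2,4-dihydroxy-6-methoxyphenyl]-3-(4-hydroxyphenyl)prop-2-en-1-one (target), via aldol adduct 9 (not isolated)
Conditions: KOH (50 % aq, ca. 20 equiv), EtOH, 0 °C → rt, Ar, 48 h; then 1 M HCl at 0 °C to pH 5
Reagents that add atoms: none
Why: Claisen–Schmidt condensation: the potassium enolate of the methyl ketone adds to the non-enolisable aldehyde and E1cB loss of water from aldol 9 gives the conjugated (E)-enone, the thermodynamic isomer, while the remote, non-acidic carbinol stereocentre is untouched.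

**Compound list**

1 | 2',4'-dihydroxy-6'-methoxyacetophenone | COc1cc(O)cc(O)c1C(C)=O | starting material
2 | 3'-iodo-2',4'-dihydroxy-6'-methoxyacetophenone | COc1cc(O)c(I)c(O)c1C(C)=O | intermediate
3 | methyl (S)-oxirane-2-carboxylate | COC(=O)[C@@H]1CO1 | starting material
4 | (S)-1-(oxiran-2-yl)ethan-1-one | CC(=O)[C@@H]1CO1 | intermediate
5 | (S)-2-(oxiran-2-yl)propan-2-ol | CC(C)(O)[C@@H]1CO1 | intermediate
6 | (2R)-1-iodo-3-methylbutane-2,3-diol | IC[C@H](O)C(C)(C)O | intermediate
7 | 1-[3-[(2S)-2,3-dihydroxy-3-methylbutyl]-2,4-dihydroxy-6-methoxyphenyl]ethan-1-one | COc1cc(O)c(C[C@H](O)C(C)(C)O)c(O)c1C(C)=O | intermediate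
8 | 4-hydroxybenzaldehyde | O=Cc1ccc(O)cc1 | starting material
9 | aldol adduct: 1-[3-[(2S)-2,3-dihydroxy-3-methylbutyl]-2,4-dihydroxy-6-methoxyphenyl]-3-hydroxy-3-(4-hydroxyphenyl)propan-1-one (both epimers at the new carbinol carbon) | COc1cc(O)c(C[C@H](O)C(C)(C)O)c(O)c1C(=O)CC(O)c1ccc(O)cc1 | intermediate
10 | (E)-1-[3-[(2S)-2,3-dihydroxy-3-methylbutyl]-2,4-dihydroxy-6-methoxyphenyl]-3-(4-hydroxyphenyl)prop-2-en-1-one | COc1cc(O)c(C[C@H](O)C(C)(C)O)c(O)c1C(=O)/C=C/c1ccc(O)cc1 | target

**Step count**

Total steps: 4. Longest linear sequence: 3 (1 → 2 → 7 → 10, or 3 → 5 → 7 → 10).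

**Steps most likely to fail, with fallbacks**

Step 3 (the proposed new coupling). The aryl iodide is flanked by two oxygens, so hydrodeiodination back to 1 may win over radical capture. The iodohydrin can also be over-reduced to 2-methylbut-3-en-2-ol. The fallback uses known polar chemistry; it sets out from epoxide 5 and comes back at 7. Commercial 5-methoxyresorcinol (COc1cc(O)cc(O)c1) is protected with MOMCl/i-Pr2NEt (CH2Cl2, 0 °C → rt) to give 1-methoxy-3,5-bis(methoxymethoxy)benzene F1. n-BuLi (THF, 0 °C) lithiates F1 between the two MOM ethers. This aryllithium (2.2 equiv, one equivalent being spent on the tertiary hydroxyl) opens 5 at its CH2 terminus with BF3·OEt2 at −78 °C, giving (2S)-1-[4-methoxy-2,6-bis(methoxymethoxy)phenyl]-3-methylbutane-2,3-diol F2. The diol is tied up with 2,2-dimethoxypropane and pyridinium p-toluenesulfonate as (4S)-4-[[4-methoxy-2,6-bis(methoxymethoxy)phenyl]methyl]-2,2,5,5-tetramethyl-1,3-dioxolane F3. A second ortho-lithiation (n-BuLi, TMEDA, THF, −20 °C) between a MOM ether and the methoxy group is quenched with N-methoxy-N-methylacetamide; the two open ring positions are equivalent, so one ketone results, 1-[6-methoxy-2,4-bis(methoxymethoxy)-3-[[(4S)-2,2,5,5-tetramethyl-1,3-dioxolan-4-yl]methyl]phenyl]ethan-1-one F4. HCl in MeOH (rt) removes both MOM groups and the acetonide and gives 7.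

Step 4 (unprotected Claisen–Schmidt). The polyanionic ketone and the phenoxide of 8 react slowly, and the chalcone can close to the flavanone on acidification. The fallback changes the substrates to the protected pair; it sets out from 7 and comes back at 10. MOMCl/K2CO3 in acetone protects only the non-chelated 4'-hydroxyl, giving 1-[3-[(2S)-2,3-dihydroxy-3-methylbutyl]-2-hydroxy-6-methoxy-4-(methoxymethoxy)phenyl]ethan-1-one F5. Condensation with commercial 4-(methoxymethoxy)benzaldehyde (COCOc1ccc(C=O)cc1; KOH, EtOH/H2O, rt) gives (E)-1-[3-[(2S)-2,3-dihydroxy-3-methylbutyl]-2-hydroxy-6-methoxy-4-(methoxymethoxy)phenyl]-3-[4-(methoxymethoxy)phenyl]prop-2-en-1-one F6. Dilute HCl in MeOH (rt) removes both MOM groups to give 10.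

Step 2 (Grignard addition beside a free oxirane). Halide or the Grignard may open the ring, and 5 is volatile and water-soluble. The fallback masks the oxirane during the addition; it sets out from 3 and comes back at 5. LiCl/AcOH in THF opens 3 at C3 to methyl (2R)-3-chloro-2-hydroxypropanoate F7. MeMgCl (3.3 equiv, THF, −78 → 0 °C) converts the ester to (2R)-1-chloro-3-methylbutane-2,3-diol F8. Powdered KOH in Et2O (0 °C → rt) closes the ring by attack of the secondary alkoxide on CH2Cl, which leaves the stereocentre untouched, and gives 5.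

**Further compounds**

F1 | step 3 | 1-methoxy-3,5-bis(methoxymethoxy)benzene | COCOc1cc(OC)cc(OCOC)c1
F2 | step 3 | (2S)-1-[4-methoxy-2,6-bis(methoxymethoxy)phenyl]-3-methylbutane-2,3-diol | COCOc1cc(OC)cc(OCOC)c1C[C@H](O)C(C)(C)O
F3 | step 3 | (4S)-4-[[4-methoxy-2,6-bis(methoxymethoxy)phenyl]methyl]-2,2,5,5-tetramethyl-1,3-dioxolane | COCOc1cc(OC)cc(OCOC)c1C[C@H](OC(C)(C)O2)C2(C)C
F4 | step 3 | 1-[6-methoxy-2,4-bis(methoxymethoxy)-3-[[(4S)-2,2,5,5-tetramethyl-1,3-dioxolan-4-yl]methyl]phenyl]ethan-1-one | COCOc1cc(OC)c(C(C)=O)c(OCOC)c1C[C@H](OC(C)(C)O2)C2(C)C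
F5 | step 4 | 1-[3-[(2S)-2,3-dihydroxy-3-methylbutyl]-2-hydroxy-6-methoxy-4-(methoxymethoxy)phenyl]ethan-1-one | COCOc1cc(OC)c(C(C)=O)c(O)c1C[C@H](O)C(C)(C)O
F6 | step 4 | (E)-1-[3-[(2S)-2,3-dihydroxy-3-methylbutyl]-2-hydroxy-6-methoxy-4-(methoxymethoxy)phenyl]-3-[4-(methoxymethoxy)phenyl]prop-2-en-1-one | COCOc1ccc(/C=C/C(=O)c2c(OC)cc(OCOC)c(C[C@H](O)C(C)(C)O)c2O)cc1
F7 | step 2 | methyl (2R)-3-chloro-2-hydroxypropanoate | ClC[C@H](O)C(=O)OC
F8 | step 2 | (2R)-1-chloro-3-methylbutane-2,3-diol | ClC[C@H](O)C(C)(C)O
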